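**Retrosynthetic overview**

1. C11=C12 is cut by a Horner–Wadsworth–Emmons disconnection into the (9Z)-C15 aldehyde 16 (bicyclic end group) and the C12 phosphonate 21 (from the C10 dialdehyde 17); ester reduction and desilylation finish.
2. The dihydrofuran ring (O1–C8 bond) is closed last, by gold-catalysed 5-endo cyclisation of the α-hydroxyallene 13; the C6=C7=C8 axis is transferred to C8.
3. The carbocycle C1–C6, the allene axis and the C5 carbinol come from one operation on the cyclopentanol–butenolide 10: 1,2-shift of C1 from C5 to alkyne carbon C6 (cyclopentane → cyclohexane) with SN2′ loss of the butenolide carboxylate from C8, then methylation of the C5 ketone in the same flask.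
4. Enabling feature: in the carbocycle the oxygen-bearing quaternary C5 is bonded to the sp2 ring-fusion carbon C6, whose exocyclic partner C7 leads to the oxygen-bearing C8, and C9=C10 is Z with C8 and C11 cis. C5 can therefore be a cyclopentanol carbon, C6–C7 an alkyne, and C8–O/C11 a temporary butenolide ring that is both leaving group and source of the Z-alkene.
5. Ring order: cyclopentane (bought as 1; C3 set by copper-catalysed borylation) → temporary butenolide (catalytic asymmetric alkynylation sets its C5, the later C8) → cyclohexane (ring expansion, butenolide opened) → dihydrofuran.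

Key step: step 7

Assumption: the SMILES is read literally, i.e. 3S,5R,8S with the C9=C10 bond Z (C8 and C11 cis) and all other chain double bonds E; carotenoid numbering is used for atoms (ring C1–C6, chain C7–C15 and C15′–C10′). Compounds 14–24 should be kept away from acid and strong light.

**Route**

Step 1
Reactants: 1 2,2-dimethylcyclopentan-1-one
Product: 2 5,5-dimethylcyclopent-2-en-1-one
Conditions: 2-iodoxybenzoic acid (IBX, 2 equiv), DMSO/toluene, 70 °C
Reagents that add atoms: none
Why: IBX dehydrogenation of a ketone to its enone; only one α-carbon carries hydrogen, so a single enone can form.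

Step 2
Reactants: 2 5,5-dimethylcyclopent-2-en-1-one
Product: 4 (4S)-4-hydroxy-2,2-dimethylcyclopentan-1-one, via pinacol boronate 3 (not isolated)
Conditions: CuCl (3 mol %), NaOt-Bu (5 mol %), (R,S)-Josiphos (3 mol %; antipode if a test run shows the opposite sense), B2pin2, MeOH, THF, rt; then 30 % H2O2, pH 7 phosphate buffer, 0 °C
Reagents that add atoms: bis(pinacolato)diboron, CC1(C)OB(OC1(C)C)B1OC(C)(C)C(C)(C)O1 (boron group of 3); hydrogen peroxide, OO (hydroxyl oxygen of 4)
Why: enantioselective conjugate borylation of a cyclic enone with a chiral monovalent copper catalyst, then stereoretentive C–B oxidation; the ligand sets this centre, which becomes C3 of the target.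

Step 3
Reactants: 4 (4S)-4-hydroxy-2,2-dimethylcyclopentan-1-one
Product: 5 (4S)-4-{[tert-butyl(dimethyl)silyl]oxy}-2,2-dimethylcyclopentan-1-one
Conditions: TBSCl, imidazole, DMF, rt
Reagents that add atoms: tert-butyldimethylsilyl chloride, CC(C)(C)[Si](C)(C)Cl
Why: standard silylation of a secondary alcohol; the bulky ether later fixes the ring conformation used for the C3 → C5 relay.

Step 4
Reactants: 5 (4S)-4-{[tert-butyl(dimethyl)silyl]oxy}-2,2-dimethylcyclopentan-1-one
Product: 6 (4S)-4-{[tert-butyl(dimethyl)silyl]oxy}-1-ethynyl-2,2-dimethylcyclopentan-1-ol (both C-1 epimers, used together)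
Conditions: HC≡CMgBr, CeCl3, THF, −78 → 0 °C
Reagents that add atoms: ethynylmagnesium bromide, C#C[Mg]Br
Why: organocerium 1,2-addition to a hindered, β-silyloxy ketone without enolisation or β-elimination; the new carbinol centre need not be controlled because it becomes the C5 carbonyl carbon in step 7.

Step 5
Reactants: 7 5-hydroxy-4-methylfuran-2(5H)-one
Product: 8 methyl (2Z)-3-methyl-4-oxobut-2-enoate
Conditions: Me3SiCHN2, toluene/MeOH 4:1, 0 °C; concentrated cold and used at once
Reagents that add atoms: (trimethylsilyl)diazomethane, C[Si](C)(C)C=[N+]=[N-] (ester methyl carbon)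
Why: diazoalkane esterification of the ring-opened carboxylic acid tautomer of the pseudo-acid should give the open-chain Z formyl ester under neutral conditions that neither isomerise it to E nor close it to the pseudo-ester.

Step 6
Reactants: 6 (4S)-4-{[tert-butyl(dimethyl)silyl]oxy}-1-ethynyl-2,2-dimethylcyclopentan-1-ol; 8 methyl (2Z)-3-methyl-4-oxobut-2-enoate
Product: 10 (5R)-5-{[(4S)-4-{[tert-butyl(dimethyl)silyl]oxy}-1-hydroxy-2,2-dimethylcyclopentyl]ethynyl}-4-methylfuran-2(5H)-one (both carbinol epimers), via Z-hydroxy enoate zinc alkoxide 9 (not isolated)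
Conditions: (S,S)-ProPhenol (20 mol %; antipode if a model run shows the opposite facial sense), Ph3P=O (40 mol %), Me2Zn (3 equiv), toluene, 0 °C → rt; aq. NH4Cl at 0 °C
Reagents that add atoms: none
Why: catalytic enantioselective zinc-alkynylation of an α,β-unsaturated aldehyde, in which the dinuclear zinc–ProPhenol catalyst and not the remote ring centre sets the carbinol (the later C8), and the cis ester captures the zinc alkoxide as the butenolide with loss of methanol.

Step 7
Reactants: 10 (5R)-5-{[(4S)-4-{[tert-butyl(dimethyl)silyl]oxy}-1-hydroxy-2,2-dimethylcyclopentyl]ethynyl}-4-methylfuran-2(5H)-one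
Product: 12 (2Z)-5-[(2R,4S)-4-{[tert-butyl(dimethyl)silyl]oxy}-2-hydroxy-2,6,6-trimethylcyclohexylidene]-3-methylpenta-2,4-dienoic acid (allene axis R), via allenyl ketone aluminium carboxylate 11 (not isolated)
Conditions: Me3Al (5 equiv), CH2Cl2, −78 → 0 °C; aqueous potassium sodium tartrate/NaH2PO4
Reagents that add atoms: trimethylaluminium, C[Al](C)C (methyl group on C5)
Why: Proposed new method: Me3Al turns the tertiary carbinol into an aluminium alkoxide (push) and binds the lactone carbonyl (pull), so the ring bond C5–C1 migrates to alkyne carbon C6 while the in-plane π bond expels the propargylic C8–O bond of the butenolide in an SN2′ sense, giving ketone/allene/(Z)-acid 11, whose aluminium-bound ketone is methylated by the excess reagent; the closest known reaction types are the organoaluminium-promoted stereospecific pinacol-type (semipinacol) 1,2-shift of β-sulfonyloxy alcohols, including its tandem form in which the new carbonyl is alkylated by the aluminium reagent, and the anti-SN2′ 1,2-shift of alkynyl ate complexes that carry a propargylic leaving group. The six-membered carbocycle is formed by one-carbon ring expansion of the cyclopentane (1,2-alkyl shift that inserts C6 between C5 and C1), not by a cyclisation, and the butenolide is opened in the same event, leaving the 9Z acid. The allene axis is set by anti alignment of the migrating bond and the leaving C8–O bond, which transfers the 5R centre of 10 to the R axis, while the carbinol centre is destroyed so that both epimers of 10 converge. C5 is set by substrate control from C3: with the silyloxy group equatorial, the axial methyl of C1 blocks axial attack on the C5 carbonyl as in 3,3,5-trimethylcyclohexanone, so the methyl enters equatorially and the hydroxyl ends up axial, trans to the C3 oxygen (5R). The step needs migration of the quaternary C(CH3)2 carbon and not of the ring CH2 (higher migratory aptitude; free rotation about the alkyne lets either bond align), displacement without prior ionisation at C8 (the electron-poor butenolide destabilises a C8 cation), and methyl transfer faster than return of the carboxylate to C7 (the carboxylate is tied up by the excess aluminium reagent). Should the displacement prove to be syn, the antipodal ligand in step 6 would supply the 5S lactone and the same product.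

Step 8
Reactants: 12 (2Z)-5-[(2R,4S)-4-{[tert-butyl(dimethyl)silyl]oxy}-2-hydroxy-2,6,6-trimethylcyclohexylidene]-3-methylpenta-2,4-dienoic acid
Product: 14 methyl (2Z)-3-[(2S,6S,7aR)-6-{[tert-butyl(dimethyl)silyl]oxy}-4,4,7a-trimethyl-2,4,5,6,7,7a-hexahydro-1-benzofuran-2-yl]but-2-enoate, via allenol methyl ester 13 (not isolated)
Conditions: Me3SiCHN2, toluene/MeOH 4:1, 0 °C; evaporate; Ph3PAuNTf2 (3 mol %), THF, 0 °C → rt
Reagents that add atoms: (trimethylsilyl)diazomethane, C[Si](C)(C)C=[N+]=[N-] (ester methyl carbon)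
Why: esterification, then 5-endo cycloisomerisation of an α-hydroxyallene to a 2,5-dihydrofuran with a monovalent gold catalyst; the C5 hydroxyl attacks C8 in the plane of the allene π bond, so the R axis should be transferred fully to the 8S centre (chain cis to the C5 methyl), and the methyl ester keeps the C11 carbonyl oxygen from competing.

Step 9
Reactants: 14 methyl (2Z)-3-[(2S,6S,7aR)-6-{[tert-butyl(dimethyl)silyl]oxy}-4,4,7a-trimethyl-2,4,5,6,7,7a-hexahydro-1-benzofuran-2-yl]but-2-enoate
Product: 15 (2Z)-3-[(2S,6S,7aR)-6-{[tert-butyl(dimethyl)silyl]oxy}-4,4,7a-trimethyl-2,4,5,6,7,7a-hexahydro-1-benzofuran-2-yl]but-2-en-1-ol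
Conditions: i-Bu2AlH (2.5 equiv), CH2Cl2, −78 °C; aqueous potassium sodium tartrate
Reagents that add atoms: none
Why: 1,2-reduction of an enoate to the allylic alcohol, which leaves the Z double bond, the silyl ether and the allylic C8 ether untouched.

Step 10
Reactants: 15 (2Z)-3-[(2S,6S,7aR)-6-{[tert-butyl(dimethyl)silyl]oxy}-4,4,7a-trimethyl-2,4,5,6,7,7a-hexahydro-1-benzofuran-2-yl]but-2-en-1-ol
Product: 16 (2Z)-3-[(2S,6S,7aR)-6-{[tert-butyl(dimethyl)silyl]oxy}-4,4,7a-trimethyl-2,4,5,6,7,7a-hexahydro-1-benzofuran-2-yl]but-2-enal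
Conditions: MnO2 (activated, excess), CH2Cl2, 0 °C → rt, dark
Reagents that add atoms: none
Why: neutral, chemoselective allylic oxidation that should keep the 9Z geometry and the acid-labile C8 ether.

Step 11
Reactants: 17 (2E,4E,6E)-2,7-dimethylocta-2,4,6-trienedial (2.5 equiv, excess recovered)
Product: 18 ethyl (2E,4E,6E,8E)-4,9-dimethyl-10-oxodeca-2,4,6,8-tetraenoate
Conditions: Ph3P=CHCO2Et (1 equiv), CH2Cl2, 0 °C → rt
Reagents that add atoms: ethyl (triphenylphosphoranylidene)acetate, CCOC(=O)C=P(c1ccccc1)(c1ccccc1)c1ccccc1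
Why: E-selective Wittig reaction of a stabilised ylide; the excess of the symmetric dialdehyde limits double olefination.

Step 12
Reactants: 18 ethyl (2E,4E,6E,8E)-4,9-dimethyl-10-oxodeca-2,4,6,8-tetraenoate
Product: 19 ethyl (2E,4E,6E,8E)-10-hydroxy-4,9-dimethyldeca-2,4,6,8-tetraenoate
Conditions: NaBH4, EtOH, −20 °C
Reagents that add atoms: none
Why: chemoselective reduction of the aldehyde in the presence of the conjugated ester.

Step 13
Reactants: 19 ethyl (2E,4E,6E,8E)-10-hydroxy-4,9-dimethyldeca-2,4,6,8-tetraenoate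
Product: 20 ethyl (2E,4E,6E,8E)-10-bromo-4,9-dimethyldeca-2,4,6,8-tetraenoate
Conditions: PBr3 (0.4 equiv), pyridine (cat.), Et2O, −10 °C
Reagents that add atoms: phosphorus tribromide, BrP(Br)Br
Why: bromination of a primary allylic alcohol; the fully conjugated primary bromide is the favoured allylic isomer.

Step 14
Reactants: 20 ethyl (2E,4E,6E,8E)-10-bromo-4,9-dimethyldeca-2,4,6,8-tetraenoate
Product: 21 ethyl (2E,4E,6E,8E)-10-(diethoxyphosphoryl)-4,9-dimethyldeca-2,4,6,8-tetraenoate
Conditions: P(OEt)3, 85 °C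
Reagents that add atoms: triethyl phosphite, CCOP(OCC)OCC
Why: Michaelis–Arbuzov reaction of an allylic bromide.

Step 15
Reactants: 16 (2Z)-3-[(2S,6S,7aR)-6-{[tert-butyl(dimethyl)silyl]oxy}-4,4,7a-trimethyl-2,4,5,6,7,7a-hexahydro-1-benzofuran-2-yl]but-2-enal; 21 ethyl (2E,4E,6E,8E)-10-(diethoxyphosphoryl)-4,9-dimethyldeca-2,4,6,8-tetraenoate
Product: 22 ethyl (2E,4E,6E,8E,10E,12Z)-13-[(2S,6S,7aR)-6-{[tert-butyl(dimethyl)silyl]oxy}-4,4,7a-trimethyl-2,4,5,6,7,7a-hexahydro-1-benzofuran-2-yl]-4,9-dimethyltetradeca-2,4,6,8,10,12-hexaenoate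
Conditions: 21, NaN(SiMe3)2 (1.0 equiv), THF, −78 °C; then 16, −78 → 0 °C
Reagents that add atoms: none
Why: Horner–Wadsworth–Emmons olefination, E-selective for C11=C12; the Z-enal is the electrophile, so the 9Z bond should be preserved as in 9-cis-retinoid syntheses, and the weakly basic delocalised anion should add faster than it can deprotonate C8.

Step 16
Reactants: 22 ethyl (2E,4E,6E,8E,10E,12Z)-13-[(2S,6S,7aR)-6-{[tert-butyl(dimethyl)silyl]oxy}-4,4,7a-trimethyl-2,4,5,6,7,7a-hexahydro-1-benzofuran-2-yl]-4,9-dimethyltetradeca-2,4,6,8,10,12-hexaenoate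
Product: 23 (2E,4E,6E,8E,10E,12Z)-13-[(2S,6S,7aR)-6-{[tert-butyl(dimethyl)silyl]oxy}-4,4,7a-trimethyl-2,4,5,6,7,7a-hexahydro-1-benzofuran-2-yl]-4,9-dimethyltetradeca-2,4,6,8,10,12-hexaen-1-ol
Conditions: i-Bu2AlH (3 equiv), THF, −78 °C; aqueous potassium sodium tartrate
Reagents that add atoms: none
Why: 1,2-reduction of the polyenoate to the primary allylic alcohol (C10′) under non-acidic work-up.

Step 17
Reactants: 23 (2E,4E,6E,8E,10E,12Z)-13-[(2S,6S,7aR)-6-{[tert-butyl(dimethyl)silyl]oxy}-4,4,7a-trimethyl-2,4,5,6,7,7a-hexahydro-1-benzofuran-2-yl]-4,9-dimethyltetradeca-2,4,6,8,10,12-hexaen-1-ol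
Product: 24 (2E,4E,6E,8E,10E,12Z)-13-[(2S,6S,7aR)-6-hydroxy-4,4,7a-trimethyl-2,4,5,6,7,7a-hexahydro-1-benzofuran-2-yl]-4,9-dimethyltetradeca-2,4,6,8,10,12-hexaen-1-ol (CNP0263491.3)
Conditions: Bu4NF, THF, 0 °C → rt
Reagents that add atoms: none
Why: fluoride desilylation under non-acidic conditions, which avoids ionisation and epimerisation at the doubly allylic C8 ether.

**Compound list**

1 | 2,2-dimethylcyclopentan-1-one | CC1(C)CCCC1=O | starting material
2 | 5,5-dimethylcyclopent-2-en-1-one | CC1(C)CC=CC1=O | intermediate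
3 | (4S)-2,2-dimethyl-4-(4,4,5,5-tetramethyl-1,3,2-dioxaborolan-2-yl)cyclopentan-1-one | CC1(C)C[C@H](B2OC(C)(C)C(C)(C)O2)CC1=O | intermediate
4 | (4S)-4-hydroxy-2,2-dimethylcyclopentan-1-one | CC1(C)C[C@H](O)CC1=O | intermediate
5 | (4S)-4-{[tert-butyl(dimethyl)silyl]oxy}-2,2-dimethylcyclopentan-1-one | CC1(C)C[C@H](O[Si](C)(C)C(C)(C)C)CC1=O | intermediate
6 | (4S)-4-{[tert-butyl(dimethyl)silyl]oxy}-1-ethynyl-2,2-dimethylcyclopentan-1-ol (both C-1 epimers) | CC1(C)C[C@H](O[Si](C)(C)C(C)(C)C)CC1(O)C#C | intermediate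
7 | 5-hydroxy-4-methylfuran-2(5H)-one | CC1=CC(=O)OC1O | starting material
8 | methyl (2Z)-3-methyl-4-oxobut-2-enoate | COC(=O)/C=C(C)\C=O | intermediate
9 | zinc alkoxide of methyl (2Z,4R)-6-[(4S)-4-{[tert-butyl(dimethyl)silyl]oxy}-1-hydroxy-2,2-dimethylcyclopentyl]-4-hydroxy-3-methylhex-2-en-5-ynoate (SMILES of the parent alcohol) | COC(=O)/C=C(C)\[C@@H](O)C#CC1(O)C[C@@H](O[Si](C)(C)C(C)(C)C)CC1(C)C | intermediate
10 | (5R)-5-{[(4S)-4-{[tert-butyl(dimethyl)silyl]oxy}-1-hydroxy-2,2-dimethylcyclopentyl]ethynyl}-4-methylfuran-2(5H)-one (both carbinol epimers) | CC1=CC(=O)O[C@H]1C#CC1(O)C[C@@H](O[Si](C)(C)C(C)(C)C)CC1(C)C | intermediate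
11 | (2Z)-5-[(4S)-4-{[tert-butyl(dimethyl)silyl]oxy}-2,2-dimethyl-6-oxocyclohexylidene]-3-methylpenta-2,4-dienoic acid, allene axis R (formed as its aluminium carboxylate) | OC(=O)/C=C(C)\C([H])=[C@@]=C1C(C)(C)C[C@H](O[Si](C)(C)C(C)(C)C)CC1=O | intermediate
12 | (2Z)-5-[(2R,4S)-4-{[tert-butyl(dimethyl)silyl]oxy}-2-hydroxy-2,6,6-trimethylcyclohexylidene]-3-methylpenta-2,4-dienoic acid, allene axis R | OC(=O)/C=C(C)\C([H])=[C@@]=C1C(C)(C)C[C@H](O[Si](C)(C)C(C)(C)C)C[C@@]1(C)O | intermediate
13 | methyl (2Z)-5-[(2R,4S)-4-{[tert-butyl(dimethyl)silyl]oxy}-2-hydroxy-2,6,6-trimethylcyclohexylidene]-3-methylpenta-2,4-dienoate, allene axis R | COC(=O)/C=C(C)\C([H])=[C@@]=C1C(C)(C)C[C@H](O[Si](C)(C)C(C)(C)C)C[C@@]1(C)O | intermediate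
14 | methyl (2Z)-3-[(2S,6S,7aR)-6-{[tert-butyl(dimethyl)silyl]oxy}-4,4,7a-trimethyl-2,4,5,6,7,7a-hexahydro-1-benzofuran-2-yl]but-2-enoate | COC(=O)/C=C(C)\[C@@H]1C=C2C(C)(C)C[C@H](O[Si](C)(C)C(C)(C)C)C[C@@]2(C)O1 | intermediate
15 | (2Z)-3-[(2S,6S,7aR)-6-{[tert-butyl(dimethyl)silyl]oxy}-4,4,7a-trimethyl-2,4,5,6,7,7a-hexahydro-1-benzofuran-2-yl]but-2-en-1-ol | OC/C=C(C)\[C@@H]1C=C2C(C)(C)C[C@H](O[Si](C)(C)C(C)(C)C)C[C@@]2(C)O1 | intermediate
16 | (2Z)-3-[(2S,6S,7aR)-6-{[tert-butyl(dimethyl)silyl]oxy}-4,4,7a-trimethyl-2,4,5,6,7,7a-hexahydro-1-benzofuran-2-yl]but-2-enal | O=C/C=C(C)\[C@@H]1C=C2C(C)(C)C[C@H](O[Si](C)(C)C(C)(C)C)C[C@@]2(C)O1 | intermediate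
17 | (2E,4E,6E)-2,7-dimethylocta-2,4,6-trienedial | O=C/C(C)=C/C=C/C=C(C)/C=O | starting material
18 | ethyl (2E,4E,6E,8E)-4,9-dimethyl-10-oxodeca-2,4,6,8-tetraenoate | CCOC(=O)/C=C/C(C)=C/C=C/C=C(C)/C=O | intermediate
19 | ethyl (2E,4E,6E,8E)-10-hydroxy-4,9-dimethyldeca-2,4,6,8-tetraenoate | CCOC(=O)/C=C/C(C)=C/C=C/C=C(C)/CO | intermediate
20 | ethyl (2E,4E,6E,8E)-10-bromo-4,9-dimethyldeca-2,4,6,8-tetraenoate | CCOC(=O)/C=C/C(C)=C/C=C/C=C(C)/CBr | intermediate
21 | ethyl (2E,4E,6E,8E)-10-(diethoxyphosphoryl)-4,9-dimethyldeca-2,4,6,8-tetraenoate | CCOC(=O)/C=C/C(C)=C/C=C/C=C(C)/CP(=O)(OCC)OCC | intermediate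
22 | ethyl (2E,4E,6E,8E,10E,12Z)-13-[(2S,6S,7aR)-6-{[tert-butyl(dimethyl)silyl]oxy}-4,4,7a-trimethyl-2,4,5,6,7,7a-hexahydro-1-benzofuran-2-yl]-4,9-dimethyltetradeca-2,4,6,8,10,12-hexaenoate | C/C(=C/C=C/C(C)=C/C=C/C=C(C)/C=C/C(=O)OCC)[C@@H]1C=C2C(C)(C)C[C@H](O[Si](C)(C)C(C)(C)C)C[C@@]2(C)O1 | intermediate
23 | (2E,4E,6E,8E,10E,12Z)-13-[(2S,6S,7aR)-6-{[tert-butyl(dimethyl)silyl]oxy}-4,4,7a-trimethyl-2,4,5,6,7,7a-hexahydro-1-benzofuran-2-yl]-4,9-dimethyltetradeca-2,4,6,8,10,12-hexaen-1-ol | C/C(=C/C=C/C(C)=C/C=C/C=C(C)/C=C/CO)[C@@H]1C=C2C(C)(C)C[C@H](O[Si](C)(C)C(C)(C)C)C[C@@]2(C)O1 | intermediate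
24 | (2E,4E,6E,8E,10E,12Z)-13-[(2S,6S,7aR)-6-hydroxy-4,4,7a-trimethyl-2,4,5,6,7,7a-hexahydro-1-benzofuran-2-yl]-4,9-dimethyltetradeca-2,4,6,8,10,12-hexaen-1-ol | C/C(=C/C=C/C(C)=C/C=C/C=C(C)/C=C/CO)[C@@H]1C=C2C(C)(C)C[C@H](O)C[C@@]2(C)O1 | target

**Step count and risks**

Total: 17 steps. Longest linear sequence: 12 steps (1–4, 6–10, 15–17); steps 5 and 11–14 make the two side fragments.

Steps most likely to fail:

1. Step 7 (the step with the new-method label). The shift may stall because a lactone carboxylate is only a moderate leaving group. The C8–O bond may ionise before migration, with loss of the axial information. The ring CH2 may migrate in place of C(CH3)2. The liberated carboxylate may return to C7 of the allenyl ketone (2-pyranone formation) before methyl transfer. The methyl group may add without facial control.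

2. Step 6. Aldehyde 8 may isomerise from Z to E before it reacts, the cis ester may lower the facial selectivity, and the zinc methoxide set free on lactonisation may epimerise the acidic C5–H of the butenolide; each erodes the centre that controls C8. The fallback sets out from 6 and comes back at 10. Under the same zinc–ProPhenol catalysis 6 is added to commercial ethyl (2E)-3-methyl-4-oxobut-2-enoate, a configurationally stable enal, to give ethyl (2E,4R)-6-[(4S)-4-{[tert-butyl(dimethyl)silyl]oxy}-1-hydroxy-2,2-dimethylcyclopentyl]-4-hydroxy-3-methylhex-2-en-5-ynoate F1. Acetone-sensitised irradiation (300 nm) then isomerises the E double bond, and the Z isomer should lactonise spontaneously under neutral conditions to 10.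

3. Step 8. The ester carbonyl oxygen, held cis to C8, may attack the gold-activated allene in place of the hydroxyl, or reversible gold–allene species may partly scramble the axis of the conjugated vinylallene. The fallback sets out from 13 (isolated after the esterification) and comes back at 14. Iodoetherification with N-iodosuccinimide (NaHCO3, CH2Cl2, 0 °C; 5-endo, same in-plane attack on C8) gives methyl (2Z)-3-[(2R,6S,7aR)-6-{[tert-butyl(dimethyl)silyl]oxy}-3-iodo-4,4,7a-trimethyl-2,4,5,6,7,7a-hexahydro-1-benzofuran-2-yl]but-2-enoate F2. Hydrodeiodination with Bu3SnH and Pd(PPh3)4 (THF, rt) then gives 14.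

**Further compounds**

F1 | step 6 | ethyl (2E,4R)-6-[(4S)-4-{[tert-butyl(dimethyl)silyl]oxy}-1-hydroxy-2,2-dimethylcyclopentyl]-4-hydroxy-3-methylhex-2-en-5-ynoate | CCOC(=O)/C=C(C)/[C@@H](O)C#CC1(O)C[C@@H](O[Si](C)(C)C(C)(C)C)CC1(C)C
F2 | step 8 | methyl (2Z)-3-[(2R,6S,7aR)-6-{[tert-butyl(dimethyl)silyl]oxy}-3-iodo-4,4,7a-trimethyl-2,4,5,6,7,7a-hexahydro-1-benzofuran-2-yl]but-2-enoate | COC(=O)/C=C(C)\[C@@H]1C(I)=C2C(C)(C)C[C@H](O[Si](C)(C)C(C)(C)C)C[C@@]2(C)O1
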